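Readings and results were generated by integration from invented constants.

Slowness is not what the eta run shows: it reads 9.8% target at 8.00 min and 9.8% at 50.0 min, with 90.9% of the starting material still there.

| flask | starting material | reagent | second substrate | protic impurity | remark | time |
|---|---|---|---|---|---|---|
| beta | 0.070 M | 0.025 M | 0.050 M (fed, over 1.0 min) | 0.050 M | run made earlier |  |
| alpha | 0.11 M | 0.025 M | 0.050 M (fed, over 1.0 min) | 0.050 M | run made earlier |  |
| eta | 0.050 M | 0.013 M | 0.050 M (fed, over 1.0 min) | 0.050 M | run made earlier |  |
| flask | 0.050 M | 0.0250 M | 0.0500 M (fed, over 1.0 min) | 0.0500 M |  | 1.0 h |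

- beta (time / min: target / %, starting material / %): 4.00: 13.9, 85.8; 6.00: 14.1, 85.7; 10.0: 15.5, 85.0; 20.0: 15.0, 85.9; 30.0: 15.0, 84.4; 50.0: 16.3, 84.0
- alpha (time / min: target / %, starting material / %): 8.00: 13.2, 87.9; 15.0: 12.3, 87.4; 25.0: 12.6, 87.0; 30.0: 13.1, 86.6; 40.0: 11.8, 87.7; 50.0: 11.8, 87.0
- eta (time / min: target / %, starting material / %): 4.00: 8.4, 91.3; 8.00: 9.8, 90.4; 15.0: 9.8, 90.9; 25.0: 9.0, 90.6; 50.0: 9.8, 90.9

(scatter of a reading: 0.5 percentage points)

- the reaction counts as stopped when no species that holds the starting material changes by six tenths of a point or more over the second half of the time

* the state of affairs at 1.0 h: stopped, and by what, or still going (the reagent has run out first / all of the starting material has reacted / forward and back rates have come level / it is still moving)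
* how much target there is at 1.0 h, in percent of the starting material charged

Target stops at a different share in each run, yet one number comes out level across them: the plateau quotient, an apparent equilibrium constant, c(target)/(c(starting material)·c(reagent)), each free amount taken as charge minus target. Mean target of 15.0% (beta), 12.5% (alpha) and 9.36% (eta) gives 12.1 /M, 12.6 /M and 12.4 /M; call their mean Q, 12.4 /M. Second substrate and protic impurity stand at the same charges in these runs and in your flask, so leave them there: Q was read at them.

In your flask, treat target x as the correction to the charges: x = Q(c(starting material) − x)(c(reagent) − x) gives 0.00849 M, so I expect 17.0% target, with 66.0% of the reagent still free and forward and back rates level.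

The forecast says the reagent has run out first, with 17.6% target (16.3% to 19%), reasoning that “the reagent is split between starting material and protic impurity”; my reckoning differs from it on the ending.

The flask's state at 1.00 h is this: forward and back rates have come level, with 17.4% target and 64.8% of the reagent left.

    second substrate + protic impurity → quenched substrate (k = 3.20 /M/s)
    second substrate + reagent ⇌ second product (K = 69.0 /M, k = 0.640 /M/s)
    starting material + reagent ⇌ target (K = 13.0 /M, k = 0.260 /M/s)

At 1.00 h the target step taken by itself, both ways together, has a relaxation half-life of 0.331 min, short against 1.0 h, but the flask is not still in every species: second product falls from 1.05 × 10⁻⁴ M at 1.00 h to 9.85 × 10⁻⁶ M at 10.0 h, and protic impurity from 0.391% to 0.0372% of its charge. Put through Q as a correction, that fall of second product, counted as reagent set free, is worth 0.057 percentage points of target, less than the scatter of 0.5 points; the later reading makes no difference worth watching, and target stands at 17.5% at 10.0 h.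

For the neighbour flask with 0.085 M starting material, Q gives 0.0119 M target, which is 14.0% of its charge; computed, that flask stands at 14.3%.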